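**Plan**

- The chain is numbered C1 (on guaiacyl ring A) to C7 (on catechol ring B). Retrosynthesis removes the two acetates and three benzyl ethers, saturates C1=C2, cuts C7–aryl (ring B) as a B-alkyl Suzuki bond, and then cuts C1=C2 and C6=C7 together as the two alkenes of one ring-opening cross-metathesis.
- Enabling feature: C2–C6, with the syn oxygens on C3 and C5, are the five ring carbons of cis-cyclopent-4-ene-1,3-diol (C2 and C6 are its alkene carbons). The chain is therefore a meso ring whose two ends differ only in the aryl group they will carry.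
- Forward order: bridge the meso diol as a di-tert-butylsilylene, open the carbocycle with O-benzyl-4-vinylguaiacol (ring A enters, a vinyl group is left at C6=C7), hydroborate the vinyl group and couple it to the ring-B bromide, saturate C1=C2, exchange the silylene for two acetates, debenzylate.
- No ring of the target is formed; the only rings handled are the cyclopentene that is opened and the temporary dioxasilinane.
- Stereochemistry: the syn relation of C3/C5 is inherited from the cis-diol; the absolute configuration (3R,5S) is fixed when the chiral molybdenum catalyst selects which alkene carbon becomes C2.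

Key step: step 3

Assumption: the sense of induction of the chiral catalyst on this untested bridged substrate cannot be predicted with certainty; the two mirror images of the biphenolate complex are equally accessible, and the one that leads to (4S,6R)-6 is assigned by the first run.

**Route**

Step 1
Reactants: 1 cis-cyclopent-4-ene-1,3-diol; 2 di-tert-butylsilyl bis(trifluoromethanesulfonate)
Product: 3 (1R,5S)-3,3-di-tert-butyl-2,4-dioxa-3-silabicyclo[3.2.1]oct-6-ene (meso)
Conditions: 2 (1.05 equiv, slow addition), 2,6-lutidine (3 equiv), CH2Cl2/DMF, high dilution, 0 °C to rt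
Reagents that add atoms: di-tert-butylsilyl bis(trifluoromethanesulfonate) (compound 2), CC(C)(C)[Si](OS(=O)(=O)C(F)(F)F)(OS(=O)(=O)C(F)(F)F)C(C)(C)C
Why: Cyclic silylene protection of a 1,3-diol: the bis(triflate) silylates one hydroxyl and the second Si–O bond then forms intramolecularly onto the cis-disposed hydroxyl, the long Si–O bonds letting the O–Si–O unit span the two pseudo-axial oxygens as cyclic boronates of cis-cyclopentane-1,3-diols do; no stereocentre is created.

Step 2
Reactants: 4 2-methoxy-4-vinylphenol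
Product: 5 1-(benzyloxy)-2-methoxy-4-vinylbenzene
Conditions: BnBr, K2CO3, DMF, rt (trace BHT)
Reagents that add atoms: benzyl bromide, BrCc1ccccc1
Why: Williamson ether synthesis on a phenoxide, which removes the acidic phenol that would destroy the molybdenum alkylidene of step 3; the vinyl group is inert to these conditions.

Step 3
Reactants: 3 (1R,5S)-3,3-di-tert-butyl-2,4-dioxa-3-silabicyclo[3.2.1]oct-6-ene; 5 1-(benzyloxy)-2-methoxy-4-vinylbenzene
Product: 6 (4S,6R)-4-[(E)-2-(4-benzyloxy-3-methoxyphenyl)ethenyl]-2,2-di-tert-butyl-6-ethenyl-1,3,2-dioxasilinane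
Conditions: 5 (2 equiv), Mo(N-2,6-iPr2C6H3)(CHCMe2Ph)[3,3'-tBu2-5,5',6,6'-Me4-biphenyl-2,2'-diolate] (5 mol %, the enantiomer that furnishes 4S,6R), C6H6, 22 °C, N2
Reagents that add atoms: none
Why: The neophylidene of the hexavalent molybdenum complex exchanges with 5 to give the arylidene, which adds [2+2] to the bridged alkene of 3 from the face syn to the CH2 bridge; cycloreversion of the molybdacyclobutane opens the cyclopentene, placing the aryl-substituted C1=C2 alkene on one carbinol carbon and a new alkylidene on the other, which a second molecule of 5 turns into the terminal C6=C7 vinyl group while regenerating the arylidene. The closest known reaction type is the molybdenum- or ruthenium-catalysed enantioselective ring-opening cross-metathesis of meso norbornenes and 8-oxabicyclo[3.2.1]oct-6-enes with styrenes, of which this silylene-bridged bicyclo[3.2.1]octene is a close structural relative. No ring is closed: the carbocycle is cleaved and the six-membered dioxasilinane, already present as the bridge, is carried into the product. Both carbinol stereocentres already exist in meso 3 with their cis relation locked by the bridge, and the chiral biphenolate decides which of the two enantiotopic alkene carbons receives the arylidene, which alone sets the absolute configuration (4S,6R). The step needs enantiotopic-site selection, ring opening ahead of styrene homodimerisation and a single cross-metathesis event; bridge strain should make 3 far more reactive than 5 or the hindered vinyl group of 6, and the excess of 5 should cap the ring-opened alkylidene before it adds another molecule of 3. The E geometry expected at C1=C2 is of no consequence because that alkene is saturated in step 6.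

Step 4
Reactants: 7 4-bromobenzene-1,2-diol
Product: 8 4-bromo-1,2-bis(benzyloxy)benzene
Conditions: BnBr (2.4 equiv), K2CO3, DMF, rt, N2
Reagents that add atoms: benzyl bromide, BrCc1ccccc1
Why: Double Williamson ether synthesis on the catechol, run under nitrogen to avoid quinone formation; the aryl bromide is untouched.

Step 5
Reactants: 6 (4S,6R)-4-[(E)-2-(4-benzyloxy-3-methoxyphenyl)ethenyl]-2,2-di-tert-butyl-6-ethenyl-1,3,2-dioxasilinane; 9 9-borabicyclo[3.3.1]nonane (9-BBN); 8 4-bromo-1,2-bis(benzyloxy)benzene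
Product: 11 (4S,6S)-4-[(E)-2-(4-benzyloxy-3-methoxyphenyl)ethenyl]-6-{2-[3,4-bis(benzyloxy)phenyl]ethyl}-2,2-di-tert-butyl-1,3,2-dioxasilinane, via B-alkyl-9-BBN adduct 10 (not isolated)
Conditions: 9 (1.3 equiv), THF, 0 °C to rt; then 8, PdCl2(dppf) (5 mol %), aq. K3PO4, DMF, 50 °C
Reagents that add atoms: none
Why: Anti-Markovnikov hydroboration with 9-BBN is selective for the monosubstituted vinyl group over the conjugated 1,2-disubstituted styrenyl alkene, and the primary alkylborane then undergoes B-alkyl Suzuki–Miyaura coupling with the aryl bromide under zerovalent palladium, forming C7–aryl without touching either stereocentre.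

Step 6
Reactants: 11 (4S,6S)-4-[(E)-2-(4-benzyloxy-3-methoxyphenyl)ethenyl]-6-{2-[3,4-bis(benzyloxy)phenyl]ethyl}-2,2-di-tert-butyl-1,3,2-dioxasilinane
Product: 12 (4R,6S)-4-[2-(4-benzyloxy-3-methoxyphenyl)ethyl]-6-{2-[3,4-bis(benzyloxy)phenyl]ethyl}-2,2-di-tert-butyl-1,3,2-dioxasilinane
Conditions: 2-nitrobenzenesulfonohydrazide (excess, in portions), Et3N, CH2Cl2, rt
Reagents that add atoms: none
Why: Diimide reduction: diimide released from the sulfonohydrazide transfers two hydrogens to the non-polar C1=C2 bond through a concerted cyclic transition state, so the allylic C3–O bond, the benzyl ethers and the silylene should escape hydrogenolysis and the stereocentres stay untouched (only the descriptor at C3 changes).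

Step 7
Reactants: 12 (4R,6S)-4-[2-(4-benzyloxy-3-methoxyphenyl)ethyl]-6-{2-[3,4-bis(benzyloxy)phenyl]ethyl}-2,2-di-tert-butyl-1,3,2-dioxasilinane
Product: 13 (3R,5S)-1-(4-benzyloxy-3-methoxyphenyl)-7-[3,4-bis(benzyloxy)phenyl]heptane-3,5-diol
Conditions: HF·pyridine, THF, 0 °C to rt
Reagents that add atoms: none
Why: Fluoride-mediated desilylation driven by Si–F bond formation cleaves both Si–O bonds of the silylene, while benzyl and methyl aryl ethers are inert and the C–O bonds at C3 and C5 are not broken.

Step 8
Reactants: 13 (3R,5S)-1-(4-benzyloxy-3-methoxyphenyl)-7-[3,4-bis(benzyloxy)phenyl]heptane-3,5-diol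
Product: 14 (3R,5S)-1-(4-benzyloxy-3-methoxyphenyl)-7-[3,4-bis(benzyloxy)phenyl]heptane-3,5-diyl diacetate
Conditions: Ac2O, pyridine, DMAP (cat.), CH2Cl2, rt
Reagents that add atoms: acetic anhydride, CC(=O)OC(C)=O
Why: DMAP-catalysed O-acetylation of the two secondary alcohols, the only free hydroxyls because all three phenols are still benzylated; acylation occurs at oxygen with retention at C3 and C5.

Step 9
Reactants: 14 (3R,5S)-1-(4-benzyloxy-3-methoxyphenyl)-7-[3,4-bis(benzyloxy)phenyl]heptane-3,5-diyl diacetate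
Product: 15 (3R,5S)-7-(3,4-dihydroxyphenyl)-1-(4-hydroxy-3-methoxyphenyl)heptane-3,5-diyl diacetate
Conditions: H2 (1 atm), Pd/C (10 wt %), EtOAc, rt
Reagents that add atoms: none
Why: Heterogeneous catalytic hydrogenolysis cleaves the three benzyl aryl ethers, whereas the acetates sit on non-benzylic secondary carbons and are not hydrogenolysed; the neutral aprotic medium avoids acetyl migration.

**Compound list**

1 | cis-cyclopent-4-ene-1,3-diol (meso) | O[C@H]1C=C[C@@H](O)C1 | starting material
2 | di-tert-butylsilyl bis(trifluoromethanesulfonate) | CC(C)(C)[Si](OS(=O)(=O)C(F)(F)F)(OS(=O)(=O)C(F)(F)F)C(C)(C)C | starting material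
3 | (1R,5S)-3,3-di-tert-butyl-2,4-dioxa-3-silabicyclo[3.2.1]oct-6-ene (meso) | C1=C[C@H]2C[C@@H]1O[Si](C(C)(C)C)(C(C)(C)C)O2 | intermediate
4 | 2-methoxy-4-vinylphenol | COc1cc(C=C)ccc1O | starting material
5 | 1-(benzyloxy)-2-methoxy-4-vinylbenzene | COc1cc(C=C)ccc1OCc1ccccc1 | intermediate
6 | (4S,6R)-4-[(E)-2-(4-benzyloxy-3-methoxyphenyl)ethenyl]-2,2-di-tert-butyl-6-ethenyl-1,3,2-dioxasilinane (4,6-cis) | COc1cc(/C=C/[C@@H]2C[C@H](C=C)O[Si](C(C)(C)C)(C(C)(C)C)O2)ccc1OCc1ccccc1 | intermediate
7 | 4-bromobenzene-1,2-diol | Oc1ccc(Br)cc1O | starting material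
8 | 4-bromo-1,2-bis(benzyloxy)benzene | Brc1ccc(OCc2ccccc2)c(OCc2ccccc2)c1 | intermediate
9 | 9-borabicyclo[3.3.1]nonane (9-BBN) | B1C2CCCC1CCC2 | starting material
10 | 9-{2-[(4S,6S)-6-[(E)-2-(4-benzyloxy-3-methoxyphenyl)ethenyl]-2,2-di-tert-butyl-1,3,2-dioxasilinan-4-yl]ethyl}-9-borabicyclo[3.3.1]nonane | COc1cc(/C=C/[C@@H]2C[C@H](CCB3C4CCCC3CCC4)O[Si](C(C)(C)C)(C(C)(C)C)O2)ccc1OCc1ccccc1 | intermediate
11 | (4S,6S)-4-[(E)-2-(4-benzyloxy-3-methoxyphenyl)ethenyl]-6-{2-[3,4-bis(benzyloxy)phenyl]ethyl}-2,2-di-tert-butyl-1,3,2-dioxasilinane (4,6-cis) | COc1cc(/C=C/[C@@H]2C[C@H](CCc3ccc(OCc4ccccc4)c(OCc4ccccc4)c3)O[Si](C(C)(C)C)(C(C)(C)C)O2)ccc1OCc1ccccc1 | intermediate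
12 | (4R,6S)-4-[2-(4-benzyloxy-3-methoxyphenyl)ethyl]-6-{2-[3,4-bis(benzyloxy)phenyl]ethyl}-2,2-di-tert-butyl-1,3,2-dioxasilinane (4,6-cis) | COc1cc(CC[C@@H]2C[C@H](CCc3ccc(OCc4ccccc4)c(OCc4ccccc4)c3)O[Si](C(C)(C)C)(C(C)(C)C)O2)ccc1OCc1ccccc1 | intermediate
13 | (3R,5S)-1-(4-benzyloxy-3-methoxyphenyl)-7-[3,4-bis(benzyloxy)phenyl]heptane-3,5-diol (syn) | COc1cc(CC[C@H](C[C@H](CCc2ccc(OCc3ccccc3)c(OCc3ccccc3)c2)O)O)ccc1OCc1ccccc1 | intermediate
14 | (3R,5S)-1-(4-benzyloxy-3-methoxyphenyl)-7-[3,4-bis(benzyloxy)phenyl]heptane-3,5-diyl diacetate | COc1cc(CC[C@H](C[C@H](CCc2ccc(OCc3ccccc3)c(OCc3ccccc3)c2)OC(C)=O)OC(C)=O)ccc1OCc1ccccc1 | intermediate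
15 | (3R,5S)-7-(3,4-dihydroxyphenyl)-1-(4-hydroxy-3-methoxyphenyl)heptane-3,5-diyl diacetate (CNP0315129.1) | COc1cc(CC[C@H](C[C@H](CCc2ccc(O)c(O)c2)OC(C)=O)OC(C)=O)ccc1O | target

**Count**

Total step count: 9. Longest linear sequence: 7 steps (steps 1, 3, 5, 6, 7, 8, 9); steps 2 and 4 prepare the two aryl partners.

**Steps most likely to fail**

1. Step 3. The catalyst may discriminate poorly between the two enantiotopic alkene carbons, 3 may oligomerise by ring-opening metathesis, the vinyl terminus may undergo a second cross-metathesis, or the moisture-sensitive alkylidene may decompose before turnover. The fallback builds the syn-diol by aldol chemistry without metathesis and sets out from aryl bromide 8. Heck reaction of 8 with allyl alcohol (Pd(OAc)2, Bu4NCl, NaHCO3, DMF, 80 °C) should give 3-[3,4-bis(benzyloxy)phenyl]propanal F1. Commercial 4-(4-hydroxy-3-methoxyphenyl)butan-2-one is benzylated (BnBr, K2CO3, DMF) to 4-(4-benzyloxy-3-methoxyphenyl)butan-2-one F2. The methyl-side boron enolate of F2, formed with Ipc2BCl and Et3N in Et2O (the antipode of the reagent that leads to the 5S aldol), is added to F1 at −78 °C and should give (5S)-1-(4-benzyloxy-3-methoxyphenyl)-7-[3,4-bis(benzyloxy)phenyl]-5-hydroxyheptan-3-one F3. Chelation-controlled Narasaka–Prasad reduction (Et2BOMe, NaBH4, THF/MeOH, −78 °C) should then set C3 syn to C5 and deliver diol 13, where the route is rejoined before step 8.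

2. Step 1. Intermolecular silylation may outrun closure of the strained bridge and give oligomeric silyl ethers, or the strained silylene may hydrolyse during isolation. The fallback uses a reversibly formed boron bridge for the ring opening and installs the silylene afterwards on the strain-free open-chain diol; it sets out from diol 1. Condensation with PhB(OH)2 (toluene, azeotropic removal of water) should give, under thermodynamic control, meso 3-phenyl-2,4-dioxa-3-borabicyclo[3.2.1]oct-6-ene F4. Ring-opening cross-metathesis of F4 with 5 under the catalyst of step 3 (whichever enantiomer leads to F5 as drawn) should give (4S,6R)-4-[(E)-2-(4-benzyloxy-3-methoxyphenyl)ethenyl]-6-ethenyl-2-phenyl-1,3,2-dioxaborinane F5. Transesterification with diethanolamine (Et2O, rt) removes the boron as its insoluble adduct and frees (1E,3S,5R)-1-(4-benzyloxy-3-methoxyphenyl)hepta-1,6-diene-3,5-diol F6. Silylation of F6 with 2 and 2,6-lutidine now closes an unstrained six-membered ring and gives 6, where the route is rejoined before step 5.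

3. Step 5. Hydroboration may not stop at the vinyl group, alkyl transfer from boron to palladium may lose to protodeboronation or β-hydride elimination, or the aqueous base may open the silylene. The fallback is a polarity-reversed, copper-catalysed sp3–sp2 coupling; it sets out from 6 and from 8. The alkylborane 10 formed from 6 and 9 is oxidised (NaBO3·4H2O, THF/H2O, rt) to 2-[(4S,6S)-6-[(E)-2-(4-benzyloxy-3-methoxyphenyl)ethenyl]-2,2-di-tert-butyl-1,3,2-dioxasilinan-4-yl]ethan-1-ol F7. An Appel reaction (I2, PPh3, imidazole, CH2Cl2) converts F7 into (4S,6R)-4-[(E)-2-(4-benzyloxy-3-methoxyphenyl)ethenyl]-2,2-di-tert-butyl-6-(2-iodoethyl)-1,3,2-dioxasilinane F8. Bromide 8 is converted with Mg in THF into [3,4-bis(benzyloxy)phenyl]magnesium bromide F9, and Li2CuCl4-catalysed coupling of F9 with F8 (THF, −20 to 0 °C) should give 11, where the route is rejoined before step 6.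

**Further compounds**

F1 | step 3 | 3-[3,4-bis(benzyloxy)phenyl]propanal | O=CCCc1ccc(OCc2ccccc2)c(OCc2ccccc2)c1
F2 | step 3 | 4-(4-benzyloxy-3-methoxyphenyl)butan-2-one | COc1cc(CCC(C)=O)ccc1OCc1ccccc1
F3 | step 3 | (5S)-1-(4-benzyloxy-3-methoxyphenyl)-7-[3,4-bis(benzyloxy)phenyl]-5-hydroxyheptan-3-one | COc1cc(CCC(=O)C[C@H](CCc2ccc(OCc3ccccc3)c(OCc3ccccc3)c2)O)ccc1OCc1ccccc1
F4 | step 1 | (1R,5S)-3-phenyl-2,4-dioxa-3-borabicyclo[3.2.1]oct-6-ene (meso) | C1=C[C@H]2C[C@@H]1OB(c1ccccc1)O2
F5 | step 1 | (4S,6R)-4-[(E)-2-(4-benzyloxy-3-methoxyphenyl)ethenyl]-6-ethenyl-2-phenyl-1,3,2-dioxaborinane | COc1cc(/C=C/[C@@H]2C[C@H](C=C)OB(c3ccccc3)O2)ccc1OCc1ccccc1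
F6 | step 1 | (1E,3S,5R)-1-(4-benzyloxy-3-methoxyphenyl)hepta-1,6-diene-3,5-diol | COc1cc(/C=C/[C@@H](O)C[C@@H](O)C=C)ccc1OCc1ccccc1
F7 | step 5 | 2-[(4S,6S)-6-[(E)-2-(4-benzyloxy-3-methoxyphenyl)ethenyl]-2,2-di-tert-butyl-1,3,2-dioxasilinan-4-yl]ethan-1-ol | COc1cc(/C=C/[C@@H]2C[C@H](CCO)O[Si](C(C)(C)C)(C(C)(C)C)O2)ccc1OCc1ccccc1
F8 | step 5 | (4S,6R)-4-[(E)-2-(4-benzyloxy-3-methoxyphenyl)ethenyl]-2,2-di-tert-butyl-6-(2-iodoethyl)-1,3,2-dioxasilinane | COc1cc(/C=C/[C@@H]2C[C@H](CCI)O[Si](C(C)(C)C)(C(C)(C)C)O2)ccc1OCc1ccccc1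
F9 | step 5 | [3,4-bis(benzyloxy)phenyl]magnesium bromide | Br[Mg]c1ccc(OCc2ccccc2)c(OCc2ccccc2)c1
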